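The cyclohexene ring is cut at the C-5–C-6 bond (spiro carbon to allylic CH2) and at the C-7=C-8 enoate bond. Both bonds form in one photochemical operation: an α-diazoketone on the quaternary cyclopentane carbon undergoes Wolff rearrangement, ring carbon C-5 migrating with retention to the diazo carbon (C-6), and the ketene carbon (C-7) is then acylated by the α-carbon of a pendant β-methoxyacrylate (C-8), closing the six-membered ring. The step exploits the fully substituted spiro centre C-5 between the cyclopentane and cyclohexene rings: its configuration is set beforehand by a sterically easy alkylation of a nepetalactone-derived acid dianion and is simply carried through. The precursor is a cyclopentane carrying diazoacetyl and methoxyacrylate arms.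

Key step: step 5

Remark: (4aS,7S,7aR)-nepetalactone, the main constituent of commercial catnip oil, is taken as purchasable; locants in spirocyclic names are those of the target (C-1 methyl-bearing, C-4 side-chain-bearing, C-5 spiro, C-6 to C-10 the six-membered ring, C-9 the carbinol).

Step 1
Reactants: 1 (4aS,7S,7aR)-nepetalactone
Product: 2 (4S,4aR,7S,7aR)-dihydronepetalactone
Conditions: H2 (1 atm), 10% Pd/C, EtOAc, rt
Reagents that add atoms: none
Why: Heterogeneous catalytic hydrogenation should add H2 to the enol-ether C=C from the convex face of the cis-fused bicycle (the face of the two ring-fusion hydrogens), which sets the side-chain methyl stereocentre as in the known major dihydro isomer.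

Step 2
Reactants: 2 (4S,4aR,7S,7aR)-dihydronepetalactone
Product: 5 (1R,2R,5S)-2-[(2S)-1-(tert-butyldimethylsilyloxy)propan-2-yl]-5-methylcyclopentane-1-carboxylic acid, via lithium hydroxy carboxylate 3 (not isolated), via bis-silyl derivative 4 (not isolated)
Conditions: LiOH, THF/H2O, rt; evaporate; TBSCl, imidazole, DMF, rt; then THF/H2O, AcOH (cat.)
Reagents that add atoms: lithium hydroxide [Li+].[OH-]; tert-butyldimethylsilyl chloride CC(C)(C)[Si](C)(C)Cl
Why: Saponification opens the lactone, silylation traps the primary alcohol so that it cannot re-lactonise, and the labile silyl ester is hydrolysed selectively, with no stereocentre of consequence touched (the α-carbon is enolised in step 3).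

Step 3
Reactants: 5 (1R,2R,5S)-2-[(2S)-1-(tert-butyldimethylsilyloxy)propan-2-yl]-5-methylcyclopentane-1-carboxylic acid; 6 methyl (E)-4-bromo-3-methoxybut-2-enoate
Product: 8 (1R,2R,5S)-2-[(2S)-1-(tert-butyldimethylsilyloxy)propan-2-yl]-1-[(2E)-2,4-dimethoxy-4-oxobut-2-en-1-yl]-5-methylcyclopentane-1-carboxylic acid, via dilithium enediolate 7 (not isolated)
Conditions: LiN(iPr)2 (2.3 equiv), THF, −78 °C to rt; then 6, DMPU, −78 °C to 0 °C; aq. citric acid
Reagents that add atoms: none
Why: Alkylation of a carboxylic acid dianion with a reactive allylic bromide should create the quaternary centre, the planar enediolate being attacked anti to the bulky silyloxypropyl substituent (on the face of the ring methyl), so that the carboxyl ends cis to the side chain.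

Step 4
Reactants: 8 quaternary acid
Product: 10 methyl (2E)-4-[1-(diazoacetyl)-2-[(2S)-1-(tert-butyldimethylsilyloxy)propan-2-yl]-5-methylcyclopentyl]-3-methoxybut-2-enoate (ring configuration as in 8), via acid chloride 9 (not isolated)
Conditions: 1-chloro-N,N,2-trimethylprop-1-en-1-amine, CH2Cl2, 0 °C to rt; then CH2N2 (3 equiv), Et2O, 0 °C
Reagents that add atoms: diazomethane C=[N+]=[N-]
Why: First stage of an Arndt–Eistert sequence, in which neutral acid chloride formation spares the enol ether and silyl ether and acylation of diazomethane gives the α-diazoketone without touching the quaternary stereocentre.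

Step 5
Reactants: 10 α-diazoketone
Product: 12 methyl 9-methoxy-1-methyl-7-oxo-4-[(2S)-1-(tert-butyldimethylsilyloxy)propan-2-yl]spiro[4.5]dec-8-ene-8-carboxylate (stereocentres as in 19), via ketene 11 (not isolated)
Conditions: hν (365 nm), PhMe (0.005 M), rt; then 60 °C
Reagents that add atoms: none
Why: Proposed new method: photolysis of the s-cis α-diazoketone expels N2 with concerted 1,2-shift of the quaternary ring carbon to the diazo carbon (Wolff rearrangement, making the C-5–C-6 bond), and the ketene is then attacked at its central carbon by the nucleophilic α-carbon of the β-methoxyacrylate (C-7–C-8 bond), after which proton transfer from C-8 to C-6 gives the vinylogous ester. The closest known reaction types are the Wolff rearrangement with intramolecular capture of the ketene by π-nucleophiles and the C-acylation of β-alkoxyacrylates and enamino esters by acylating agents. The six-membered ring closes in a 6-(enolendo)-exo mode onto the sp-hybridised ketene carbon. The only stereocentre concerned, spiro C-5, is not created here: the migrating carbon keeps its configuration, so the arrangement fixed in step 3 (new CH2 cis to the side chain) is transferred unchanged. The step needs rearrangement to win over carbene cyclopropanation of the acrylate, and C-acylation to win over ketene dimerisation or [2+2] closure; metal-free irradiation, high dilution and a tether that lets only the acrylate α-carbon reach the ketene carbon in a strain-free ring should secure this.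

Step 6
Reactants: 12 spiro vinylogous ester
Product: 14 methyl (1S,4R,5S)-4-[(2S)-1-hydroxypropan-2-yl]-1-methyl-9-oxospiro[4.5]dec-7-ene-8-carboxylate, via allylic alcohol 13 (not isolated)
Conditions: NaBH4, CeCl3·7H2O, MeOH, −40 °C; then 1 M HCl, THF, rt
Reagents that add atoms: water O
Why: Stork–Danheiser transposition, in which Luche 1,2-reduction of the vinylogous-ester ketone and acid hydrolysis of the enol ether with loss of water move the carbonyl to C-9 and unveil the C-7=C-8 enoate, the acid also cleaving the silyl ether.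

Step 7
Reactants: 14 enone alcohol
Product: 15 methyl (1S,4R,5S,9S)-9-hydroxy-4-[(2S)-1-hydroxypropan-2-yl]-1-methylspiro[4.5]dec-7-ene-8-carboxylate
Conditions: (R)-2-methyl-CBS-oxazaborolidine (20 mol%), catecholborane (2.5 equiv), PhMe, −78 °C; MeOH, pH 7 buffer
Reagents that add atoms: none
Why: Corey–Bakshi–Shibata reduction should deliver hydride 1,2 to the ring ketone with the ester-bearing alkenyl carbon as the large group, so the (R)-catalyst gives the (9S)-alcohol under reagent control while the free primary alcohol merely consumes extra borane.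

Step 8
Reactants: 15 diol; 16 3-methyl-1-(triphenyl-λ5-phosphanylidene)butan-2-one
Product: 18 methyl (1S,4R,5S,9S)-9-hydroxy-1-methyl-4-[(2R,3E)-6-methyl-5-oxohept-3-en-2-yl]spiro[4.5]dec-7-ene-8-carboxylate, via aldehyde 17 (not isolated)
Conditions: PhI(OAc)2, TEMPO (10 mol%), CH2Cl2, rt; then 16, 40 °C
Reagents that add atoms: none
Why: One-pot oxoammonium oxidation and Wittig olefination, the oxidation being selective for the primary over the hindered secondary allylic alcohol and the keto-stabilised ylide trapping the α-branched aldehyde at once (which limits epimerisation of the adjacent methyl stereocentre) to give the (E)-enone.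

Step 9
Reactants: 18 side-chain enone
Product: 19 methyl (1S,4R,5S,9S)-9-hydroxy-1-methyl-4-[(2R)-6-methyl-5-oxoheptan-2-yl]spiro[4.5]dec-7-ene-8-carboxylate (CNP0116894.1)
Conditions: [(Ph3P)CuH]6 (0.4 equiv), PhH/THF, H2O (2 equiv), rt
Reagents that add atoms: none
Why: Conjugate reduction by the hexameric monovalent copper hydride should reduce the disubstituted enone far faster than the α-substituted ring enoate and leave the allylic alcohol and both carbonyl groups intact.

Compound list
1 | (4aS,7S,7aR)-nepetalactone (cis,trans-nepetalactone) | O=C1[C@H]2[C@@H](C(C)=CO1)CC[C@@H]2C | starting material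
2 | (4S,4aR,7S,7aR)-dihydronepetalactone | O=C1[C@H]2[C@@H]([C@H](C)CO1)CC[C@@H]2C | intermediate
3 | lithium 2-(1-hydroxypropan-2-yl)-5-methylcyclopentane-1-carboxylate, stereocentres as in 2 (not isolated) | [Li+].[O-]C(=O)[C@H]1[C@@H]([C@H](C)CO)CC[C@@H]1C | intermediate
4 | tert-butyldimethylsilyl ester of 5 (bis-silyl derivative, not isolated) | CC(C)(C)[Si](C)(C)OC(=O)[C@H]1[C@@H]([C@H](C)CO[Si](C)(C)C(C)(C)C)CC[C@@H]1C | intermediate
5 | (1R,2R,5S)-2-[(2S)-1-(tert-butyldimethylsilyloxy)propan-2-yl]-5-methylcyclopentane-1-carboxylic acid | OC(=O)[C@H]1[C@@H]([C@H](C)CO[Si](C)(C)C(C)(C)C)CC[C@@H]1C | intermediate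
6 | methyl (E)-4-bromo-3-methoxybut-2-enoate | COC(=O)/C=C(/OC)CBr | starting material
7 | dilithium enediolate of 5 (not isolated) | [Li+].[Li+].[O-]C([O-])=C1[C@@H]([C@H](C)CO[Si](C)(C)C(C)(C)C)CC[C@@H]1C | intermediate
8 | (1R,2R,5S)-2-[(2S)-1-(tert-butyldimethylsilyloxy)propan-2-yl]-1-[(2E)-2,4-dimethoxy-4-oxobut-2-en-1-yl]-5-methylcyclopentane-1-carboxylic acid (carboxyl cis to the side chain, acrylate arm cis to the ring methyl) | OC(=O)[C@@]1(C/C(OC)=C\C(=O)OC)[C@@H]([C@H](C)CO[Si](C)(C)C(C)(C)C)CC[C@@H]1C | intermediate
9 | acid chloride of 8 (not isolated) | ClC(=O)[C@@]1(C/C(OC)=C\C(=O)OC)[C@@H]([C@H](C)CO[Si](C)(C)C(C)(C)C)CC[C@@H]1C | intermediate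
10 | α-diazoketone: diazoacetyl in place of the carboxyl of 8 | [N-]=[N+]=CC(=O)[C@@]1(C/C(OC)=C\C(=O)OC)[C@@H]([C@H](C)CO[Si](C)(C)C(C)(C)C)CC[C@@H]1C | intermediate
11 | ketene: 2-oxoethenyl group on the quaternary carbon in the position the acyl group held (not isolated) | O=C=C[C@@]1(C/C(OC)=C\C(=O)OC)[C@@H]([C@H](C)CO[Si](C)(C)C(C)(C)C)CC[C@@H]1C | intermediate
12 | methyl 9-methoxy-1-methyl-7-oxo-4-[(2S)-1-(tert-butyldimethylsilyloxy)propan-2-yl]spiro[4.5]dec-8-ene-8-carboxylate (C-1, C-4, C-5 as in 19) | O=C1C[C@@]2(CC(OC)=C1C(=O)OC)[C@@H]([C@H](C)CO[Si](C)(C)C(C)(C)C)CC[C@@H]2C | intermediate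
13 | C-7 alcohol of 12, both C-7 epimers (not isolated) | OC1C[C@@]2(CC(OC)=C1C(=O)OC)[C@@H]([C@H](C)CO[Si](C)(C)C(C)(C)C)CC[C@@H]2C | intermediate
14 | methyl (1S,4R,5S)-4-[(2S)-1-hydroxypropan-2-yl]-1-methyl-9-oxospiro[4.5]dec-7-ene-8-carboxylate | COC(=O)C1=CC[C@@]2(CC1=O)[C@@H]([C@H](C)CO)CC[C@@H]2C | intermediate
15 | methyl (1S,4R,5S,9S)-9-hydroxy-4-[(2S)-1-hydroxypropan-2-yl]-1-methylspiro[4.5]dec-7-ene-8-carboxylate | COC(=O)C1=CC[C@@]2(C[C@@H]1O)[C@@H]([C@H](C)CO)CC[C@@H]2C | intermediate
16 | 3-methyl-1-(triphenyl-λ5-phosphanylidene)butan-2-one | CC(C)C(=O)C=P(c1ccccc1)(c1ccccc1)c1ccccc1 | starting material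
17 | side-chain aldehyde from 15 (2-oxo-1-methylethyl group at C-4, not isolated) | COC(=O)C1=CC[C@@]2(C[C@@H]1O)[C@@H]([C@H](C)C=O)CC[C@@H]2C | intermediate
18 | methyl (1S,4R,5S,9S)-9-hydroxy-1-methyl-4-[(2R,3E)-6-methyl-5-oxohept-3-en-2-yl]spiro[4.5]dec-7-ene-8-carboxylate | COC(=O)C1=CC[C@@]2(C[C@@H]1O)[C@@H]([C@H](C)/C=C/C(=O)C(C)C)CC[C@@H]2C | intermediate
19 | methyl (1S,4R,5S,9S)-9-hydroxy-1-methyl-4-[(2R)-6-methyl-5-oxoheptan-2-yl]spiro[4.5]dec-7-ene-8-carboxylate (CNP0116894.1) | COC(=O)C1=CC[C@@]2(C[C@@H]1O)[C@@H]([C@H](C)CCC(=O)C(C)C)CC[C@@H]2C | target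

Total step count: 9. Longest linear sequence: 9 steps (1 to 19).

Steps most likely to fail

1. Step 5 (Proposed new method). After the Wolff shift the ketene may dimerise, add adventitious nucleophiles or close to a cyclobutanone faster than the weakly nucleophilic acrylate carbon acylates it, and some carbene may cyclopropanate the acrylate. The fallback sets out from 10 and returns at 14, forming the two ring bonds in separate, known steps. Silver-benzoate-catalysed Wolff rearrangement of 10 (PhCO2Ag, Et3N, THF) in the presence of N,O-dimethylhydroxylamine gives the homologated N-methoxy-N-methylamide F1. Reduction with iBu2AlH at −78 °C gives the aldehyde F2. Aqueous HCl in THF cleaves the enol ether and the silyl ether to the aldehyde β-keto ester F3, and piperidinium acetate then closes the ring by intramolecular Knoevenagel condensation to 14.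

2. Step 3. Facial discrimination at the planar enediolate may be low, or proton transfer from the acidic allylic bromide to the strongly basic dianion may stall the alkylation. The fallback sets out from 2 and returns at 8, using the ring fusion instead of sterics. The lithium enolate of lactone 2 (LiN(iPr)2, THF, −78 °C) is alkylated with 6 on the face that keeps the bicycle cis-fused, giving the alkylated lactone F4. LiOH then opens it to the lithium hydroxy carboxylate F5, TBSCl and imidazole give the bis-silyl derivative F6, and mild aqueous hydrolysis of the silyl ester gives 8.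

3. Step 6. Hydride may add in conjugate fashion at the methoxy-bearing carbon with loss of methoxide, which would transpose the ring the wrong way round and leave the carbonyl at C-7. The fallback sets out from 12 and returns at 14 without any hydride. Deprotonation at C-6 with KN(SiMe3)2 and trapping with PhNTf2 gives the dienyl triflate F7. Formate reduction (Pd(OAc)2, PPh3, HCO2H, Bu3N, DMF) gives the methoxy diene F8, and 1 M HCl in THF hydrolyses the dienol ether to the conjugated enone and removes the silyl ether, giving 14.

Further compounds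
F1 | step 5 | homologated N-methoxy-N-methylamide (CH2C(=O)N(OMe)Me arm cis to the side chain) | CON(C)C(=O)C[C@@]1(C/C(OC)=C\C(=O)OC)[C@@H]([C@H](C)CO[Si](C)(C)C(C)(C)C)CC[C@@H]1C
F2 | step 5 | homologated aldehyde | O=CC[C@@]1(C/C(OC)=C\C(=O)OC)[C@@H]([C@H](C)CO[Si](C)(C)C(C)(C)C)CC[C@@H]1C
F3 | step 5 | aldehyde β-keto ester with free primary alcohol | O=CC[C@@]1(CC(=O)CC(=O)OC)[C@@H]([C@H](C)CO)CC[C@@H]1C
F4 | step 3 | 7a-alkylated dihydronepetalactone (cis-fused, acrylate arm cis to the ring methyl) | O=C1[C@@]2(C/C(OC)=C\C(=O)OC)[C@@H]([C@H](C)CO1)CC[C@@H]2C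
F5 | step 3 | lithium hydroxy carboxylate from F4 | [Li+].[O-]C(=O)[C@@]1(C/C(OC)=C\C(=O)OC)[C@@H]([C@H](C)CO)CC[C@@H]1C
F6 | step 3 | bis-silyl derivative (silyl ester of 8) | CC(C)(C)[Si](C)(C)OC(=O)[C@@]1(C/C(OC)=C\C(=O)OC)[C@@H]([C@H](C)CO[Si](C)(C)C(C)(C)C)CC[C@@H]1C
F7 | step 6 | dienyl triflate of 12 (C-6=C-7 enol triflate) | O=S(=O)(OC1=C[C@@]2(CC(OC)=C1C(=O)OC)[C@@H]([C@H](C)CO[Si](C)(C)C(C)(C)C)CC[C@@H]2C)C(F)(F)F
F8 | step 6 | methoxy diene (C-6=C-7 and C-8=C-9 double bonds) | C1=C[C@@]2(CC(OC)=C1C(=O)OC)[C@@H]([C@H](C)CO[Si](C)(C)C(C)(C)C)CC[C@@H]2C
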